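## Retrosynthetic overview

1. The target is an achiral, symmetric N,N'-dibenzylurea. Both benzylic C–N bonds are cut at once, giving urea and two equivalents of a 2,3,6-tribromo-4,5-dihydroxybenzyl electrophile (a para-quinone methide released from the benzyl alcohol).
2. The benzyl alcohol goes back to the corresponding benzaldehyde by C=O reduction.
3. The aldehyde goes back to 3,4-dihydroxybenzaldehyde by three ring C–Br disconnections (exhaustive electrophilic bromination directed by the free catechol).
4. No ring is formed in the route. Both benzene rings are bought in with the starting aldehyde, and no protecting groups are used.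

Assumption: the target has no stereocentre and no stereogenic double bond, so the "single enantiomer" request has no bearing and the SMILES carries no stereo descriptors.

## Route

Step 1
Reactants: 1 3,4-dihydroxybenzaldehyde
Product: 4 2,3,6-tribromo-4,5-dihydroxybenzaldehyde, via 3-bromo-4,5-dihydroxybenzaldehyde 2 (not isolated), via 2,3-dibromo-4,5-dihydroxybenzaldehyde 3 (not isolated)
Conditions: Br2 (4.5 equiv), Fe powder (5 mol %), glacial AcOH, 25 °C, 2 h, then 75 °C, 12 h; aq NaHSO3, precipitation from water
Reagents that add atoms: bromine, BrBr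
Why: Electrophilic aromatic substitution, in which the two free OH groups activate all three open positions (ortho to the 4-OH first, para to the 3-OH second, the crowded site between CHO and the 3-OH last), so excess Br2 with heat fills them all while the formyl group survives in water-free AcOH; no stereocentre is formed.

Step 2
Reactants: 4 2,3,6-tribromo-4,5-dihydroxybenzaldehyde
Product: 5 2,3,6-tribromo-4,5-dihydroxybenzyl alcohol
Conditions: NaBH4 (2 equiv), THF–H2O (5:1), 0 °C, 30 min; 1 M HCl to pH 4 at 0 °C, EtOAc extraction, evaporation below 30 °C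
Reagents that add atoms: none
Why: Chemoselective borohydride 1,2-reduction of the aldehyde, in which aryl bromides are inert, the extra hydride covers the acidic catechol protons, and the low temperature and alcohol-free medium prevent over-reduction through the quinone methide and ether formation on work-up; no stereocentre is formed.

Step 3
Reactants: 5 2,3,6-tribromo-4,5-dihydroxybenzyl alcohol (2.05 equiv), 6 urea (1.0 equiv)
Product: 9 N,N'-bis(2,3,6-tribromo-4,5-dihydroxybenzyl)urea, via para-quinone methide 7 (not isolated), via N-(2,3,6-tribromo-4,5-dihydroxybenzyl)urea 8 (not isolated)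
Conditions: p-TsOH·H2O (10 mol %), 1,4-dioxane (0.2 M), N2, 80 °C, 12 h; cool, add water, filter, recrystallise from acetone–water
Reagents that add atoms: none
Why: Acid-catalysed dehydrative N-benzylation of urea (biomimetic aza-1,6-addition to a para-quinone methide), which works because the para-OH drives loss of water, the fully substituted ring rules out Friedel–Crafts self-condensation, O-adducts (ethers, isoureas) revert to 7 while the N-adducts do not, and the free NH2 of 8 is far less hindered than its benzylated NH, so the second benzyl group ends up on the other nitrogen; no stereocentre is formed.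

## Compound list

1 | 3,4-dihydroxybenzaldehyde (protocatechualdehyde) | O=Cc1ccc(O)c(O)c1 | starting material
2 | 3-bromo-4,5-dihydroxybenzaldehyde | O=Cc1cc(O)c(O)c(Br)c1 | intermediate
3 | 2,3-dibromo-4,5-dihydroxybenzaldehyde | O=Cc1cc(O)c(O)c(Br)c1Br | intermediate
4 | 2,3,6-tribromo-4,5-dihydroxybenzaldehyde | O=Cc1c(Br)c(O)c(O)c(Br)c1Br | intermediate
5 | 2,3,6-tribromo-4,5-dihydroxybenzyl alcohol | OCc1c(Br)c(O)c(O)c(Br)c1Br | intermediate
6 | urea | NC(N)=O | starting material
7 | 2,3,5-tribromo-6-hydroxy-4-methylidenecyclohexa-2,5-dien-1-one (para-quinone methide) | C=C1C(Br)=C(Br)C(=O)C(O)=C1Br | intermediate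
8 | N-(2,3,6-tribromo-4,5-dihydroxybenzyl)urea | NC(=O)NCc1c(Br)c(O)c(O)c(Br)c1Br | intermediate
9 | N,N'-bis(2,3,6-tribromo-4,5-dihydroxybenzyl)urea (CNP0353106.0, achiral) | O=C(NCc1c(Br)c(O)c(O)c(Br)c1Br)NCc1c(Br)c(O)c(O)c(Br)c1Br | target

Total step count: 3
Longest linear sequence: 3

## Steps most likely to fail, with fallbacks

**Step 3 (highest risk).**
- Risk: poor conversion of the sparingly soluble urea, mixtures of mono-, bis- and over-benzylated ureas, or persistent dibenzyl ether.
- The fallback sets out from 4 and comes back to the route at 9.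
- It replaces the quinone methide chemistry by an ordinary amine-plus-carbonyl-donor urea synthesis on a capped catechol.
- Compound 4 is O-methylated (MeI, K2CO3, DMF) to 2,3,6-tribromo-4,5-dimethoxybenzaldehyde F5. Condensation with NH2OH·HCl and NaOAc in EtOH gives (E)-2,3,6-tribromo-4,5-dimethoxybenzaldehyde oxime F6, and BH3·THF at reflux reduces this to 2,3,6-tribromo-4,5-dimethoxybenzylamine F7 without touching the aryl bromides.
- Carbonyldiimidazole (0.5 equiv, THF) converts half of the amine into N-(2,3,6-tribromo-4,5-dimethoxybenzyl)imidazole-1-carboxamide F8. This takes up the other half to give N,N'-bis(2,3,6-tribromo-4,5-dimethoxybenzyl)urea F9.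
- BBr3 (CH2Cl2, −78 °C to 25 °C, then ice water) cleaves the four methyl ethers to give 9.

**Step 1.**
- Risk: the formyl group holds the reaction at the dibromide, or forcing conditions cause bromodeformylation or oxidation.
- The fallback sets out from 3 and comes back to the route at 5.
- The bromination is stopped with 2.1 equiv Br2 at 25 °C and 3 is isolated. The last bromine is then brought in only after the deactivating C=O has gone.
- NaBH4 reduces 3 to 2,3-dibromo-4,5-dihydroxybenzyl alcohol F1. HBr in AcOH turns this into 2,3-dibromo-4,5-dihydroxybenzyl bromide F2, whose CH2Br group, unlike CH2OH, is not displaced by ipso attack.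
- Br2 (1.1 equiv) in the same pot fills the one free ring position to give 2,3,6-tribromo-4,5-dihydroxybenzyl bromide F3.
- Stirring in aqueous acetone at 25 °C hydrolyses the labile benzylic bromide to 5.

**Step 2.**
- Risk: 5 is a labile quinone methide precursor that may self-etherify on isolation or be over-reduced on long contact with borohydride.
- The fallback sets out from 4 and comes back to the route at 7, and from there at 9.
- The free alcohol is given up as the carried intermediate.
- Compound 4 is reduced with NaBH4 in MeOH at 0 °C, and the mixture is acidified at once with HCl in MeOH and warmed to 40 °C. The quinone methide is then trapped as 2,3,6-tribromo-4,5-dihydroxybenzyl methyl ether F4, a stable, crystalline, storable compound.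
- Under the conditions of step 3, F4 (2.05 equiv) loses methanol in place of water to give the same 7, which urea captures as before.

## Further compounds

F1 | step 1 | 2,3-dibromo-4,5-dihydroxybenzyl alcohol | OCc1cc(O)c(O)c(Br)c1Br
F2 | step 1 | 2,3-dibromo-4,5-dihydroxybenzyl bromide | BrCc1cc(O)c(O)c(Br)c1Br
F3 | step 1 | 2,3,6-tribromo-4,5-dihydroxybenzyl bromide | BrCc1c(Br)c(O)c(O)c(Br)c1Br
F4 | step 2 | 2,3,6-tribromo-4,5-dihydroxybenzyl methyl ether | COCc1c(Br)c(O)c(O)c(Br)c1Br
F5 | step 3 | 2,3,6-tribromo-4,5-dimethoxybenzaldehyde | O=Cc1c(Br)c(OC)c(OC)c(Br)c1Br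
F6 | step 3 | (E)-2,3,6-tribromo-4,5-dimethoxybenzaldehyde oxime | O/N=C/c1c(Br)c(OC)c(OC)c(Br)c1Br
F7 | step 3 | 2,3,6-tribromo-4,5-dimethoxybenzylamine | NCc1c(Br)c(OC)c(OC)c(Br)c1Br
F8 | step 3 | N-(2,3,6-tribromo-4,5-dimethoxybenzyl)imidazole-1-carboxamide | O=C(NCc1c(Br)c(OC)c(OC)c(Br)c1Br)n1ccnc1
F9 | step 3 | N,N'-bis(2,3,6-tribromo-4,5-dimethoxybenzyl)urea | O=C(NCc1c(Br)c(OC)c(OC)c(Br)c1Br)NCc1c(Br)c(OC)c(OC)c(Br)c1Br
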